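**Retrosynthetic overview**

- Feature: on the central benzene ring a free OH sits ortho to the oxygen of the aryl enol ether O–C(CO2H)=CH–Ar. The phenol O and the carboxyl C are the two ends of an opened six-membered 1,4-benzodioxin-2-one lactone, and that lactone is a (Z)-aurone (2-arylidene-benzofuran-3-one) with one oxygen inserted between the ketone carbon and the benzene ring.
- Disconnections, backwards: global acidolysis of two tert-butyl esters and two catechol acetonides; Heck C–C bond between the aryl bromide para to the enol ether oxygen and the acrylate of protected (R)-danshensu (E-cinnamate, stereocentre from the chiral pool); lactone C(=O)–OAr cleavage by tert-butoxide.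
- Then: Baeyer–Villiger aryl migration, aurone to benzodioxinone; aldol condensation of 5-bromobenzofuran-3(2H)-one with the acetonide of 3,4-dihydroxybenzaldehyde.
- Rings: the furanone is bought and receives its arylidene in step 2. The only ring made is the dioxinone, by expansion of the furanone in step 3, and it is opened again in step 4. The dioxole and dioxolanone rings are protecting groups.

Key step: step 3

Assumption: (R)-danshensu is used as the free acid (a sodium salt would be acidified first, not counted as a step), and all catechols are carried as acetonides so that the last step loses only acetone and isobutene.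

**Route**

Step 1
Reactants: 1 3,4-dihydroxybenzaldehyde
Product: 2 2,2-dimethyl-1,3-benzodioxole-5-carbaldehyde
Conditions: Me2C(OMe)2 (excess), TsOH·H2O (cat.), toluene, reflux, Soxhlet with 4 Å MS; wet SiO2 on work-up
Reagents that add atoms: 2,2-dimethoxypropane, COC(C)(C)OC
Why: Acid-catalysed transketalisation of the catechol with the dimethyl ketal of acetone, driven by trapping of methanol in the sieves, should close the benzodioxole, and any aldehyde dimethyl acetal formed alongside is returned to the aldehyde on wet silica.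

Step 2
Reactants: 2 2,2-dimethyl-1,3-benzodioxole-5-carbaldehyde; 3 5-bromobenzofuran-3(2H)-one
Product: 5 (Z)-5-bromo-2-[(2,2-dimethyl-1,3-benzodioxol-5-yl)methylidene]-1-benzofuran-3(2H)-one, via aldol adduct 4 (not isolated)
Conditions: neutral Al2O3, CH2Cl2, rt, dark
Reagents that add atoms: none
Why: Aldol condensation of the acidic C2 methylene of the benzofuranone with the aromatic aldehyde on alumina, followed by dehydration of adduct 4, should give the aurone as the thermodynamically preferred Z isomer (aryl cis to the ring oxygen and away from the carbonyl) under conditions that leave the ketal and the aryl bromide alone.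

Step 3
Reactants: 5 (Z)-5-bromo-2-[(2,2-dimethyl-1,3-benzodioxol-5-yl)methylidene]-1-benzofuran-3(2H)-one
Product: 7 (Z)-7-bromo-3-[(2,2-dimethyl-1,3-benzodioxol-5-yl)methylidene]-1,4-benzodioxin-2(3H)-one, via Criegee adduct 6 (not isolated)
Conditions: mCPBA (1.5 equiv), CH2Cl2, 0 °C to rt, dark; non-aqueous work-up
Reagents that add atoms: mCPBA (3-chloroperoxybenzoic acid), OOC(=O)c1cccc(Cl)c1
Why: Proposed new method: mCPBA should add to the C3 ketone of 5 to give the Criegee adduct 6, in which the arene carbon C3a shifts from C3 to the proximal peroxide oxygen as 3-chlorobenzoate leaves, so that one oxygen is inserted into the C3–C3a bond. The closest known reaction type is the Baeyer–Villiger (Dakin-type) oxidation of ortho-alkoxyaryl ketones, 1-indanones and chroman-4-ones with aryl migration, which has not been shown on the cross-conjugated ketone of an aurone. The six-membered 1,4-dioxin-2-one ring is closed by ring expansion of the furanone through this 1,2-shift (five to six members, new aryl C–O bond) and not by an end-to-end cyclisation. No stereocentre is formed, and the Z alkene is kept because neither alkene carbon takes part. The step needs migration of C3a and not of the oxygen-bearing vinyl carbon C2; the ring oxygen O1 ortho to C3a should secure this by stabilising the bridged aryl transition state, while the oxygen on C2 withdraws inductively from that carbon. It also needs attack at the ketone and not at the alkene or the ketal-bearing arene, for which the moderately electrophilic mCPBA is taken in place of CF3CO3H and the alkene is deactivated as part of an enone.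

Step 4
Reactants: 7 (Z)-7-bromo-3-[(2,2-dimethyl-1,3-benzodioxol-5-yl)methylidene]-1,4-benzodioxin-2(3H)-one
Product: 8 tert-butyl (Z)-2-(4-bromo-2-hydroxyphenoxy)-3-(2,2-dimethyl-1,3-benzodioxol-5-yl)prop-2-enoate
Conditions: KOt-Bu (1.1 equiv), THF, −78 to −20 °C (7 added to the base); AcOH quench
Reagents that add atoms: potassium tert-butoxide, CC(C)(C)[O-].[K+]
Why: Lactone alcoholysis (transesterification by nucleophilic acyl substitution) should occur because tert-butoxide adds to the activated aryl ester carbonyl and the much less basic phenoxide leaves, inverse addition keeping alkoxide in excess so that the phenoxide cannot acylate itself on a second lactone, and the Z enol ether is not touched.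

Step 5
Reactants: 9 (R)-danshensu, (R)-3-(3,4-dihydroxyphenyl)-2-hydroxypropanoic acid
Product: 11 (R)-5-[(2,2-dimethyl-1,3-benzodioxol-5-yl)methyl]-2,2-dimethyl-1,3-dioxolan-4-one, via catechol dioxolanone 10 (not isolated)
Conditions: Me2C(OMe)2/acetone, TsOH·H2O (cat.), rt; then toluene, reflux, Soxhlet with 4 Å MS, Ar
Reagents that add atoms: 2,2-dimethoxypropane, COC(C)(C)OC
Why: Double acid-catalysed transketalisation should first tie the α-hydroxy acid into the dioxolanone 10 at room temperature, which masks the alcohol against oxa-Pictet–Spengler closure onto the catechol ring, and then ketalise the catechol under reflux with removal of methanol, the stereocentre keeping all four of its bonds.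

Step 6
Reactants: 11 (R)-5-[(2,2-dimethyl-1,3-benzodioxol-5-yl)methyl]-2,2-dimethyl-1,3-dioxolan-4-one
Product: 12 (R)-3-(2,2-dimethyl-1,3-benzodioxol-5-yl)-2-hydroxypropanoic acid
Conditions: LiOH (2 equiv), THF/H2O, 0 °C; then 1 M HCl to pH 3, 0 °C
Reagents that add atoms: lithium hydroxide, [Li+].[OH-]
Why: Saponification of the activated dioxolanone (hydroxide adds to the carbonyl and the hemiketal leaving group collapses to acetone) is much faster than enolisation at 0 °C, so the α-hydroxy acid should be freed without loss of configuration while the aryl ketal survives the brief cold acidification, and any methyl ester formed in step 5 converges on the same acid.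

Step 7
Reactants: 12 (R)-3-(2,2-dimethyl-1,3-benzodioxol-5-yl)-2-hydroxypropanoic acid
Product: 13 tert-butyl (R)-3-(2,2-dimethyl-1,3-benzodioxol-5-yl)-2-hydroxypropanoate
Conditions: Cl3CC(=NH)Ot-Bu (2 equiv), CH2Cl2/cyclohexane, rt
Reagents that add atoms: tert-butyl 2,2,2-trichloroacetimidate, CC(C)(C)OC(=N)C(Cl)(Cl)Cl
Why: Trichloroacetimidate esterification should be selective because only the carboxylic acid is acidic enough to protonate the imidate and capture the tert-butyl group, whereas the secondary alcohol and the ketal need a Lewis acid that is not present.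

Step 8
Reactants: 13 tert-butyl (R)-3-(2,2-dimethyl-1,3-benzodioxol-5-yl)-2-hydroxypropanoate; 14 acryloyl chloride
Product: 15 tert-butyl (R)-2-(acryloyloxy)-3-(2,2-dimethyl-1,3-benzodioxol-5-yl)propanoate
Conditions: Et3N (1.5 equiv), CH2Cl2, −20 to 0 °C, BHT (trace)
Reagents that add atoms: none
Why: O-Acylation of the only free hydroxyl by the acid chloride takes place at oxygen, so the configuration of the adjacent carbon should be retained, and the low temperature limits polymerisation and amine addition to the acrylate.

Step 9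
Reactants: 8 tert-butyl (Z)-2-(4-bromo-2-hydroxyphenoxy)-3-(2,2-dimethyl-1,3-benzodioxol-5-yl)prop-2-enoate; 15 tert-butyl (R)-2-(acryloyloxy)-3-(2,2-dimethyl-1,3-benzodioxol-5-yl)propanoate
Product: 16 tert-butyl (R)-2-{[(E)-3-(4-{[(Z)-3-tert-butoxy-1-(2,2-dimethyl-1,3-benzodioxol-5-yl)-3-oxoprop-1-en-2-yl]oxy}-3-hydroxyphenyl)prop-2-enoyl]oxy}-3-(2,2-dimethyl-1,3-benzodioxol-5-yl)propanoate
Conditions: Pd2(dba)3 (2.5 mol%), [HP(t-Bu)3]BF4 (10 mol%), Cy2NMe (2.5 equiv), dioxane, 70 °C, Ar, dark
Reagents that add atoms: none
Why: In this Mizoroki–Heck reaction, oxidative addition into the aryl bromide, syn-carbopalladation of the terminal acrylate and syn-β-hydride elimination should give the E-cinnamate, the electron-rich bulky phosphine allowing a temperature at which the free phenol, the trisubstituted Z enol ether and the α-acyloxy ester stereocentre are kept.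

Step 10
Reactants: 16 tert-butyl (R)-2-{[(E)-3-(4-{[(Z)-3-tert-butoxy-1-(2,2-dimethyl-1,3-benzodioxol-5-yl)-3-oxoprop-1-en-2-yl]oxy}-3-hydroxyphenyl)prop-2-enoyl]oxy}-3-(2,2-dimethyl-1,3-benzodioxol-5-yl)propanoate
Product: 17 (R)-2-{[(E)-3-(4-{[(Z)-1-carboxy-2-(3,4-dihydroxyphenyl)ethenyl]oxy}-3-hydroxyphenyl)prop-2-enoyl]oxy}-3-(3,4-dihydroxyphenyl)propanoic acid (CNP0157552.2)
Conditions: TFA/H2O (9:1), 0 °C to rt, Ar, dark; H2O dilution, lyophilisation, RP-HPLC (MeCN/H2O, 0.1% HCO2H)
Reagents that add atoms: none
Why: Global acidolysis should cleave both tert-butyl esters by the alkyl–oxygen (AAL1) path with loss of isobutene and hydrolyse both catechol ketals with loss of acetone, while the cinnamate ester, the acceptor-substituted enol ether and the stereocentre are stable to cold aqueous TFA and the water present keeps the 2-hydroxyaryl ether acid in its open form.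

**Compound list**

1 | 3,4-dihydroxybenzaldehyde | O=Cc1ccc(O)c(O)c1 | starting material
2 | 2,2-dimethyl-1,3-benzodioxole-5-carbaldehyde | O=Cc1ccc2OC(C)(C)Oc2c1 | intermediate
3 | 5-bromobenzofuran-3(2H)-one | O=C1COc2ccc(Br)cc12 | starting material
4 | 5-bromo-2-[(2,2-dimethyl-1,3-benzodioxol-5-yl)(hydroxy)methyl]-1-benzofuran-3(2H)-one (aldol adduct, diastereomer mixture, not isolated) | O=C1c2cc(Br)ccc2OC1C(O)c1ccc2OC(C)(C)Oc2c1 | intermediate
5 | (Z)-5-bromo-2-[(2,2-dimethyl-1,3-benzodioxol-5-yl)methylidene]-1-benzofuran-3(2H)-one | O=C1c2cc(Br)ccc2O/C1=C\c1ccc2OC(C)(C)Oc2c1 | intermediate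
6 | (Z)-5-bromo-2-[(2,2-dimethyl-1,3-benzodioxol-5-yl)methylidene]-3-hydroxy-2,3-dihydro-1-benzofuran-3-yl 3-chloroperoxybenzoate (Criegee adduct, racemic at C3, not isolated) | OC1(OOC(=O)c2cccc(Cl)c2)c2cc(Br)ccc2O/C1=C\c1ccc2OC(C)(C)Oc2c1 | intermediate
7 | (Z)-7-bromo-3-[(2,2-dimethyl-1,3-benzodioxol-5-yl)methylidene]-1,4-benzodioxin-2(3H)-one | O=C1Oc2cc(Br)ccc2O/C1=C\c1ccc2OC(C)(C)Oc2c1 | intermediate
8 | tert-butyl (Z)-2-(4-bromo-2-hydroxyphenoxy)-3-(2,2-dimethyl-1,3-benzodioxol-5-yl)prop-2-enoate | Oc1cc(Br)ccc1O/C(=C\c1ccc2OC(C)(C)Oc2c1)C(=O)OC(C)(C)C | intermediate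
9 | (R)-danshensu, (R)-3-(3,4-dihydroxyphenyl)-2-hydroxypropanoic acid | O[C@H](Cc1ccc(O)c(O)c1)C(=O)O | starting material
10 | (R)-5-(3,4-dihydroxybenzyl)-2,2-dimethyl-1,3-dioxolan-4-one (not isolated) | CC1(C)O[C@H](Cc2ccc(O)c(O)c2)C(=O)O1 | intermediate
11 | (R)-5-[(2,2-dimethyl-1,3-benzodioxol-5-yl)methyl]-2,2-dimethyl-1,3-dioxolan-4-one | CC1(C)O[C@H](Cc2ccc3OC(C)(C)Oc3c2)C(=O)O1 | intermediate
12 | (R)-3-(2,2-dimethyl-1,3-benzodioxol-5-yl)-2-hydroxypropanoic acid | O[C@H](Cc1ccc2OC(C)(C)Oc2c1)C(=O)O | intermediate
13 | tert-butyl (R)-3-(2,2-dimethyl-1,3-benzodioxol-5-yl)-2-hydroxypropanoate | O[C@H](Cc1ccc2OC(C)(C)Oc2c1)C(=O)OC(C)(C)C | intermediate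
14 | acryloyl chloride | C=CC(=O)Cl | starting material
15 | tert-butyl (R)-2-(acryloyloxy)-3-(2,2-dimethyl-1,3-benzodioxol-5-yl)propanoate | C=CC(=O)O[C@H](Cc1ccc2OC(C)(C)Oc2c1)C(=O)OC(C)(C)C | intermediate
16 | tert-butyl (R)-2-{[(E)-3-(4-{[(Z)-3-tert-butoxy-1-(2,2-dimethyl-1,3-benzodioxol-5-yl)-3-oxoprop-1-en-2-yl]oxy}-3-hydroxyphenyl)prop-2-enoyl]oxy}-3-(2,2-dimethyl-1,3-benzodioxol-5-yl)propanoate | O=C(/C=C/c1ccc(O/C(=C\c2ccc3OC(C)(C)Oc3c2)C(=O)OC(C)(C)C)c(O)c1)O[C@H](Cc1ccc2OC(C)(C)Oc2c1)C(=O)OC(C)(C)C | intermediate
17 | (R)-2-{[(E)-3-(4-{[(Z)-1-carboxy-2-(3,4-dihydroxyphenyl)ethenyl]oxy}-3-hydroxyphenyl)prop-2-enoyl]oxy}-3-(3,4-dihydroxyphenyl)propanoic acid | O=C(/C=C/c1ccc(O/C(=C\c2ccc(O)c(O)c2)C(=O)O)c(O)c1)O[C@H](Cc1ccc(O)c(O)c1)C(=O)O | target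

**Step count and risks**

Total step count: 10. Longest linear sequence: 6 steps (1, 2, 3, 4, 9, 10 or 5, 6, 7, 8, 9, 10).

Risk 1, step 3 (Proposed new method). Several processes may defeat it:
- the peracid may fail to add to the doubly conjugated ketone;
- the oxygen-bearing vinyl carbon may migrate in place of the arene carbon;
- the exocyclic alkene may be epoxidised or the dioxole ring oxidised;
- the aryl lactone may be hydrolysed during isolation.

The fallback uses known chemistry only, sets out from aldehyde 2 and comes back to the route at lactone 7. Commercial 5-bromo-2-hydroxybenzaldehyde (O=Cc1cc(Br)ccc1O) would be O-alkylated with methyl bromoacetate (K2CO3, DMF, rt) to methyl 2-(4-bromo-2-formylphenoxy)acetate F1. Dakin-type Baeyer–Villiger oxidation of this ortho-alkoxybenzaldehyde (mCPBA, CH2Cl2) and cleavage of the aryl formate (Et3N, MeOH) should give methyl 2-(4-bromo-2-hydroxyphenoxy)acetate F2. Acid-catalysed lactonisation (TsOH cat., toluene, reflux, methanol distilled off) should give 7-bromo-1,4-benzodioxin-2(3H)-one F3. Its lithium enolate (LiHMDS, THF, −78 °C) would be added to aldehyde 2 to give 7-bromo-3-[(2,2-dimethyl-1,3-benzodioxol-5-yl)(hydroxy)methyl]-1,4-benzodioxin-2(3H)-one F4. Acid-catalysed dehydration of this benzylic alcohol (TsOH cat., toluene, 60 °C) should give the conjugated lactone 7 as the more stable Z isomer. The oxygen ortho to the ether oxygen then comes from an aldehyde Dakin oxidation instead of the aurone ring expansion.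

Risk 2, step 9. Oxidative addition into the electron-rich aryl bromide may be slow. At the temperature then needed the acrylate may polymerise, its α-acyloxy ester centre may epimerise under the amine base, or the free phenol may add to the acrylate in an oxa-Michael reaction. The fallback sets out from bromide 8 and comes back at 16. Miyaura borylation (B2pin2, Pd(dppf)Cl2, KOAc, dioxane, 80 °C) should give tert-butyl (Z)-3-(2,2-dimethyl-1,3-benzodioxol-5-yl)-2-[2-hydroxy-4-(4,4,5,5-tetramethyl-1,3,2-dioxaborolan-2-yl)phenoxy]prop-2-enoate F5. This would be joined to acrylate 15 by a base-free oxidative Heck coupling at room temperature (Pd(OAc)2, 2,9-dimethyl-1,10-phenanthroline, O2 1 atm, MeCN). The aryl–palladium species then arises by transmetalation, without heat or amine.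

Risk 3, step 10. tert-Butyl cations released next to free catechols may alkylate the electron-rich rings. The freed 2-hydroxyaryl ether acid may also re-close to the lactone while the acid is concentrated. The fallback sets out from 16 and comes back at 17, and separates the two cleavages. The tert-butyl esters would be removed first under non-protic conditions (TMSOTf, 2,6-lutidine, CH2Cl2, 0 °C; aqueous work-up to hydrolyse the silyl esters and the aryl silyl ether), the tert-butyl groups leaving as isobutene while both catechols are still ketals. This should give (R)-2-{[(E)-3-(4-{[(Z)-1-carboxy-2-(2,2-dimethyl-1,3-benzodioxol-5-yl)ethenyl]oxy}-3-hydroxyphenyl)prop-2-enoyl]oxy}-3-(2,2-dimethyl-1,3-benzodioxol-5-yl)propanoic acid F6. The ketals would then be hydrolysed in AcOH/H2O (4:1, 60 °C), where no carbocation is formed and water is in large excess, to give 17.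

Further compounds
F1 | step 3 | methyl 2-(4-bromo-2-formylphenoxy)acetate | COC(=O)COc1ccc(Br)cc1C=O
F2 | step 3 | methyl 2-(4-bromo-2-hydroxyphenoxy)acetate | COC(=O)COc1ccc(Br)cc1O
F3 | step 3 | 7-bromo-1,4-benzodioxin-2(3H)-one | O=C1COc2ccc(Br)cc2O1
F4 | step 3 | 7-bromo-3-[(2,2-dimethyl-1,3-benzodioxol-5-yl)(hydroxy)methyl]-1,4-benzodioxin-2(3H)-one (diastereomer mixture) | O=C1Oc2cc(Br)ccc2OC1C(O)c1ccc2OC(C)(C)Oc2c1
F5 | step 9 | tert-butyl (Z)-3-(2,2-dimethyl-1,3-benzodioxol-5-yl)-2-[2-hydroxy-4-(4,4,5,5-tetramethyl-1,3,2-dioxaborolan-2-yl)phenoxy]prop-2-enoate | Oc1cc(B2OC(C)(C)C(C)(C)O2)ccc1O/C(=C\c1ccc2OC(C)(C)Oc2c1)C(=O)OC(C)(C)C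
F6 | step 10 | (R)-2-{[(E)-3-(4-{[(Z)-1-carboxy-2-(2,2-dimethyl-1,3-benzodioxol-5-yl)ethenyl]oxy}-3-hydroxyphenyl)prop-2-enoyl]oxy}-3-(2,2-dimethyl-1,3-benzodioxol-5-yl)propanoic acid | O=C(/C=C/c1ccc(O/C(=C\c2ccc3OC(C)(C)Oc3c2)C(=O)O)c(O)c1)O[C@H](Cc1ccc2OC(C)(C)Oc2c1)C(=O)O
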